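**Retrosynthetic overview**

1. The cyclopentenone (ring B, C5–C9 of the 1-oxaspiro[4.4]nonane core) is cut at C6–C7 and C8–C9: the tetrasubstituted C7=C8 unit with its two methyl groups is 2-butyne, inserted as a cis-but-2-ene-2,3-diyl dianion (on titanium) between a lactone carbonyl (future C6) and a ketone (future C9).
2. Enabling feature: ketone C6 and carbinol C9 both sit on the spiro carbon C5 (a 1,3-dioxygenated C6–C5–C9 triad), C9 also carries the acetyl group, and C7/C8 carry identical substituents. The acetyl carbon can therefore be tied to C6 through a lactone oxygen, giving a spiro furan-2,4-dione (temporary ring T) that holds both electrophilic carbons on one ring and poses no regiochemical question for the alkyne.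
3. Ring T is lactic acid plus acetate: C1/C2/C3 of (S)-lactate map onto C9, the acetyl carbonyl and the acetyl methyl, and acetate maps onto C6/C5. The lactate methine is a traceless stereochemical relay: it sets C5, then together with C5 sets C9, and is finally oxidised to the acetyl carbonyl.
4. The oxolane (ring A) is closed by spiro C-alkylation at C5 after a dirhodium-carbenoid O–H insertion of a diazotetronic acid into a tertiary alcohol. That alcohol (C2 and the two side-chain centres) comes from natural phytol by Sharpless epoxidation and reductive opening.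
5. Order of ring formation: ring T (Dieckmann) → ring A (spiro-alkylation) → ring B (key step, in which ring T is opened again).

Key step: step 9

Remark: natural (2E,7R,11R)-phytol is taken as the commercial source of the side chain. The spiro core is numbered as 1-oxaspiro[4.4]nonane (O1, C2–C4, spiro C5, C6–C9) throughout.

**Route**

Step 1
Reactants: 1 (2E,7R,11R)-phytol
Product: 2 [(2R,3R)-3-methyl-3-[(4R,8R)-4,8,12-trimethyltridecyl]oxiran-2-yl]methanol
Conditions: Ti(O-i-Pr)4 (10 mol%), D-(−)-diethyl tartrate (12 mol%), t-BuOOH, 4 Å molecular sieves, CH2Cl2, −20 °C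
Reagents that add atoms: tert-butyl hydroperoxide, CC(C)(C)OO
Why: Katsuki–Sharpless asymmetric epoxidation of the (E)-trisubstituted allylic alcohol is reagent-controlled, and the D-(−)-tartrate ligand should deliver oxygen to the face that gives the (2R,3R)-epoxide (geraniol, with the same substitution pattern, gives the (2S,3S)-epoxide with the L-(+)-ligand), which fixes the quaternary C–O centre that becomes C2 of the target.

Step 2
Reactants: 2 [(2R,3R)-3-methyl-3-[(4R,8R)-4,8,12-trimethyltridecyl]oxiran-2-yl]methanol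
Product: 3 (3R,7R,11R)-3,7,11,15-tetramethylhexadecane-1,3-diol
Conditions: NaAlH2(OCH2CH2OCH3)2 (Red-Al), THF, 0 → 20 °C
Reagents that add atoms: none
Why: Hydroxyl-directed hydride delivery to C2 of the 2,3-epoxy alcohol (also the less substituted carbon) opens the epoxide regioselectively, so the C3–O bond and its configuration are kept and the 1,3-diol should result.

Step 3
Reactants: 3 (3R,7R,11R)-3,7,11,15-tetramethylhexadecane-1,3-diol
Product: 4 (3R,7R,11R)-3-hydroxy-3,7,11,15-tetramethylhexadecyl 4-methylbenzenesulfonate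
Conditions: TsCl (1.1 equiv), Et3N, DMAP (cat.), CH2Cl2, 0 °C
Reagents that add atoms: 4-methylbenzenesulfonyl chloride, Cc1ccc(cc1)S(Cl)(=O)=O
Why: Selective sulfonylation of the primary hydroxyl; the tertiary hydroxyl is too hindered to react and no stereocentre is touched.

Step 4
Reactants: 5 ethyl (2S)-2-hydroxypropanoate (ethyl (S)-lactate)
Product: 6 ethyl (2S)-2-acetoxypropanoate
Conditions: Ac2O, pyridine, DMAP (cat.), CH2Cl2, 0 → 20 °C
Reagents that add atoms: acetic anhydride, CC(=O)OC(C)=O
Why: Standard O-acylation with nucleophilic catalysis; the lactate stereocentre is not involved.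

Step 5
Reactants: 6 ethyl (2S)-2-acetoxypropanoate
Product: 7 (5S)-4-hydroxy-5-methylfuran-2(5H)-one ((S)-5-methyltetronic acid)
Conditions: LiN(SiMe3)2 (2.2 equiv), THF, −78 → 0 °C; then 1 M HCl
Reagents that add atoms: none
Why: Dieckmann (intramolecular Claisen) condensation of the acetate enolate onto the ethyl ester, driven by formation of the stable tetronate anion; the C5 stereocentre comes from the lactate and should survive the kinetic, low-temperature deprotonation.

Step 6
Reactants: 7 (5S)-4-hydroxy-5-methylfuran-2(5H)-one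
Product: 8 (5S)-3-diazo-5-methylfuran-2,4(3H,5H)-dione
Conditions: 4-acetamidobenzenesulfonyl azide, Et3N, MeCN, 0 °C
Reagents that add atoms: 4-acetamidobenzenesulfonyl azide, CC(=O)Nc1ccc(cc1)S(=O)(=O)N=[N+]=[N-]
Why: Regitz diazo transfer to the acidic C3 position of the cyclic 1,3-dicarbonyl compound; the mild base should not epimerise C5.

Step 7
Reactants: 4 (3R,7R,11R)-3-hydroxy-3,7,11,15-tetramethylhexadecyl 4-methylbenzenesulfonate; 8 (5S)-3-diazo-5-methylfuran-2,4(3H,5H)-dione
Product: 9 (5S)-4-hydroxy-5-methyl-3-{[(3R,7R,11R)-3,7,11,15-tetramethyl-1-(tosyloxy)hexadecan-3-yl]oxy}furan-2(5H)-one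
Conditions: Rh2(OAc)4 (2 mol%), benzene, 80 °C, slow addition of 8 (1.5 equiv)
Reagents that add atoms: none
Why: Dirhodium-carbenoid O–H insertion: the electrophilic carbenoid from the cyclic 2-diazo-1,3-dicarbonyl compound is captured by the tertiary alcohol and proton transfer gives the 3-alkoxytetronic acid in its enol form; the sulfonate is inert and no stereocentre is formed or touched.

Step 8
Reactants: 9 (5S)-4-hydroxy-5-methyl-3-{[(3R,7R,11R)-3,7,11,15-tetramethyl-1-(tosyloxy)hexadecan-3-yl]oxy}furan-2(5H)-one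
Product: 10 (2R,5R,8S)-2,8-dimethyl-2-[(4R,8R)-4,8,12-trimethyltridecyl]-1,7-dioxaspiro[4.4]nonane-6,9-dione
Conditions: NaH (1.0 equiv), DMF, 0 → 60 °C, 0.01 M
Reagents that add atoms: none
Why: Intramolecular C-alkylation (5-exo-tet) of the sodium tetronate at C3, the competing O-alkylation requiring a seven-membered ring; the spiro stereocentre is set by 1,3-induction, the C–C bond forming on the face of the planar enolate anti to the ring-T methyl group (as in alkylation of γ-substituted butanolide enolates), which places that methyl cis to O1 and should give the (5R) configuration, and with exactly one equivalent of base nothing remains that could epimerise C8.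

Step 9
Reactants: 10 (2R,5R,8S)-2,8-dimethyl-2-[(4R,8R)-4,8,12-trimethyltridecyl]-1,7-dioxaspiro[4.4]nonane-6,9-dione; 11 but-2-yne
Product: 15 (2R,5R,9R)-9-hydroxy-9-[(1S)-1-hydroxyethyl]-2,7,8-trimethyl-2-[(4R,8R)-4,8,12-trimethyltridecyl]-1-oxaspiro[4.4]non-7-en-6-one, via butyne–titanium complex 12 (not isolated), via oxatitanacyclopentene 13 (not isolated), via bridged titanium hemiketalate 14 (not isolated)
Conditions: Ti(O-i-Pr)4 (1.3 equiv), i-PrMgCl (2.6 equiv), 11 (1.5 equiv), Et2O, −78 → −50 °C, 2 h; then 10, −50 → 20 °C; aq. NH4Cl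
Reagents that add atoms: none
Why: Proposed new method: Ti(O-i-Pr)4 and two equivalents of i-PrMgCl give a divalent titanium–propene complex that exchanges with 11 to the titanacyclopropene 12, a cis-but-2-ene-2,3-diyl dianion equivalent; the ketone of 10 inserts into one Ti–C bond (first C–C bond, giving 13), and the remaining alkenyl–titanium bond, held cis to the new alkoxide and able to reach the lactone carbonyl through a six-membered Ti–O···C=O chelate, adds to it (second C–C bond) to give the bridged hemiketalate 14, which collapses with loss of the lactone oxygen as the side-chain alkoxide. The closest known reaction types are the Sato addition of alkyne–titanium alkoxide complexes to ketones and the titanium-mediated intramolecular nucleophilic acyl substitution of esters; running them in sequence in one flask on a keto lactone is the new element. Ring B closes in the second event, a 5-exo-trig attack of the alkenyl carbon on the lactone carbonyl, after which ring T opens. The new C9 stereocentre is set in the first event: the reagent should approach the ketone anti to the C5–O1 bond, which the spiro junction holds perpendicular to the carbonyl plane (polar Felkin–Anh), and this is also the face anti to the cis methyl group on the neighbouring ring-T carbon and away from the C2 side chain, while chelation-directed delivery from the other face is not expected because O1 is flanked by two fully substituted carbons. The step needs chemoselectivity for the ketone over the lactone in the first event, which the higher electrophilicity of the doubly α-oxygenated ketone should secure, and it needs no regiocontrol because 11 is symmetric.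

Step 10
Reactants: 15 (2R,5R,9R)-9-hydroxy-9-[(1S)-1-hydroxyethyl]-2,7,8-trimethyl-2-[(4R,8R)-4,8,12-trimethyltridecyl]-1-oxaspiro[4.4]non-7-en-6-one
Product: 16 (2R,5R,9S)-9-acetyl-9-hydroxy-2,7,8-trimethyl-2-[(4R,8R)-4,8,12-trimethyltridecyl]-1-oxaspiro[4.4]non-7-en-6-one
Conditions: IBX (1.5 equiv), DMSO, 20 °C
Reagents that add atoms: none
Why: IBX oxidation of the secondary alcohol of a secondary/tertiary 1,2-diol gives the α-hydroxy ketone without glycol cleavage, the tertiary allylic alcohol and the enone being inert; the lactate-derived stereocentre, having served as the relay, is erased and no other centre is touched.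

**Compound list**

1 | (2E,7R,11R)-3,7,11,15-tetramethylhexadec-2-en-1-ol (natural phytol) | OC/C=C(\C)CCC[C@H](C)CCC[C@H](C)CCCC(C)C | starting material
2 | [(2R,3R)-3-methyl-3-[(4R,8R)-4,8,12-trimethyltridecyl]oxiran-2-yl]methanol | OC[C@H]1O[C@]1(C)CCC[C@H](C)CCC[C@H](C)CCCC(C)C | intermediate
3 | (3R,7R,11R)-3,7,11,15-tetramethylhexadecane-1,3-diol | OCC[C@](C)(O)CCC[C@H](C)CCC[C@H](C)CCCC(C)C | intermediate
4 | (3R,7R,11R)-3-hydroxy-3,7,11,15-tetramethylhexadecyl 4-methylbenzenesulfonate | Cc1ccc(cc1)S(=O)(=O)OCC[C@](C)(O)CCC[C@H](C)CCC[C@H](C)CCCC(C)C | intermediate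
5 | ethyl (2S)-2-hydroxypropanoate | C[C@H](O)C(=O)OCC | starting material
6 | ethyl (2S)-2-acetoxypropanoate | C[C@H](OC(C)=O)C(=O)OCC | intermediate
7 | (5S)-4-hydroxy-5-methylfuran-2(5H)-one | C[C@@H]1OC(=O)C=C1O | intermediate
8 | (5S)-3-diazo-5-methylfuran-2,4(3H,5H)-dione | C[C@@H]1OC(=O)C(=[N+]=[N-])C1=O | intermediate
9 | (5S)-4-hydroxy-5-methyl-3-{[(3R,7R,11R)-3,7,11,15-tetramethyl-1-(tosyloxy)hexadecan-3-yl]oxy}furan-2(5H)-one | C[C@@H]1OC(=O)C(O[C@@](C)(CCOS(=O)(=O)c2ccc(C)cc2)CCC[C@H](C)CCC[C@H](C)CCCC(C)C)=C1O | intermediate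
10 | (2R,5R,8S)-2,8-dimethyl-2-[(4R,8R)-4,8,12-trimethyltridecyl]-1,7-dioxaspiro[4.4]nonane-6,9-dione | C[C@@H]1OC(=O)[C@@]2(CC[C@@](C)(CCC[C@H](C)CCC[C@H](C)CCCC(C)C)O2)C1=O | intermediate
11 | but-2-yne | CC#CC | starting material
12 | (η2-but-2-yne)bis(propan-2-olato)titanium (2,3-dimethyltitanacyclopropene) | CC1=C(C)[Ti]1(OC(C)C)OC(C)C | intermediate
13 | oxatitanacyclopentene from insertion of the C9 ketone of 10 into 12 (C9 alkoxide and alkenyl carbon both on titanium) | C[C@@H]1OC(=O)[C@@]2(CC[C@@](C)(CCC[C@H](C)CCC[C@H](C)CCCC(C)C)O2)[C@]13O[Ti](OC(C)C)(OC(C)C)C(C)=C3C | intermediate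
14 | bridged titanium hemiketalate (2-oxabicyclo[2.2.1]hept-5-ene core, both bridgehead oxygens on titanium) | C[C@@H]1O[C@@]2(O[Ti](OC(C)C)(OC(C)C)O3)C(C)=C(C)[C@]13[C@]24CC[C@@](C)(CCC[C@H](C)CCC[C@H](C)CCCC(C)C)O4 | intermediate
15 | (2R,5R,9R)-9-hydroxy-9-[(1S)-1-hydroxyethyl]-2,7,8-trimethyl-2-[(4R,8R)-4,8,12-trimethyltridecyl]-1-oxaspiro[4.4]non-7-en-6-one | C[C@H](O)[C@]1(O)C(C)=C(C)C(=O)[C@@]12CC[C@@](C)(CCC[C@H](C)CCC[C@H](C)CCCC(C)C)O2 | intermediate
16 | (2R,5R,9S)-9-acetyl-9-hydroxy-2,7,8-trimethyl-2-[(4R,8R)-4,8,12-trimethyltridecyl]-1-oxaspiro[4.4]non-7-en-6-one | CC(=O)[C@]1(O)C(C)=C(C)C(=O)[C@@]12CC[C@@](C)(CCC[C@H](C)CCC[C@H](C)CCCC(C)C)O2 | target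

**Summary**

Total step count: 10. Longest linear sequence: 7 steps (steps 1, 2, 3, 7, 8, 9, 10; the lactate branch, steps 4–6, is equally long).

**Steps most likely to fail**

1. Step 9 (proposed new method). The alkenyl–titanium bond of 13 may fail to add to the lactone carbonyl, because the acyl substitution has to pass through the strained bridged hemiketalate 14. Electron transfer from the low-valent titanium reagent to the doubly α-oxygenated ketone, or enolisation at the lactate-derived methine, may also compete.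
   Fallback (known chemistry): it sets out from 10 and 11 and returns at 15. The complex 12 is added to 10 as before at −50 °C, but 13 is cleaved with I2 instead of being warmed; alkyne–titanium addition to a ketone followed by iodinolysis should give (2R,5R,8S,9R)-9-hydroxy-9-[(2Z)-3-iodobut-2-en-2-yl]-2,8-dimethyl-2-[(4R,8R)-4,8,12-trimethyltridecyl]-1,7-dioxaspiro[4.4]nonan-6-one F1. Iodine–lithium exchange (t-BuLi, 3.1 equiv, THF, −78 °C) then generates a far more nucleophilic alkenyllithium, which should close ring B by a Parham-type attack on the lactone carbonyl and give 15 after work-up.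

2. Step 8. Facial discrimination by a single methyl group may be insufficient in the spiro-alkylation, leading to epimerisation of the outcome at C5, and O-alkylation of the ambident tetronate may compete.
   Fallback: it sets out from 4 and returns at 10, replacing substrate control by a reagent-controlled epoxidation and a stereospecific epoxide opening.
   - The sodium salt of triethyl phosphonoacetate is alkylated with 4 (NaH, NaI, DMF, 60 °C) to ethyl (5R,9R,13R)-2-(diethoxyphosphoryl)-5-hydroxy-5,9,13,17-tetramethyloctadecanoate F2 (C2 epimers).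
   - Horner–Wadsworth–Emmons olefination with commercial (S)-2-[(tert-butyldimethylsilyl)oxy]propanal (LiCl, DBU, MeCN) should give ethyl (2E,4S)-4-[(tert-butyldimethylsilyl)oxy]-2-[(3R,7R,11R)-3-hydroxy-3,7,11,15-tetramethylhexadecyl]pent-2-enoate F3.
   - Reduction with i-Bu2AlH (CH2Cl2, −78 °C) gives (2E,4S)-4-[(tert-butyldimethylsilyl)oxy]-2-[(3R,7R,11R)-3-hydroxy-3,7,11,15-tetramethylhexadecyl]pent-2-en-1-ol F4.
   - Katsuki–Sharpless epoxidation (Ti(O-i-Pr)4, D-(−)-diethyl tartrate, t-BuOOH, −20 °C) should give {(2R,3R)-3-[(1S)-1-[(tert-butyldimethylsilyl)oxy]ethyl]-2-[(3R,7R,11R)-3-hydroxy-3,7,11,15-tetramethylhexadecyl]oxiran-2-yl}methanol F5.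
   - Camphorsulfonic acid (CH2Cl2, 0 °C) closes ring A by 5-exo attack of the tertiary hydroxyl on the fully substituted epoxide carbon with inversion, giving (1R,2S)-2-[(tert-butyldimethylsilyl)oxy]-1-{(2S,5R)-2-(hydroxymethyl)-5-methyl-5-[(4R,8R)-4,8,12-trimethyltridecyl]oxolan-2-yl}propan-1-ol F6, with the spiro carbon in the required sense.
   - TEMPO/PhI(OAc)2 (MeCN–H2O) oxidises the primary alcohol to (2R,5R)-2-{(1R,2S)-2-[(tert-butyldimethylsilyl)oxy]-1-hydroxypropyl}-5-methyl-5-[(4R,8R)-4,8,12-trimethyltridecyl]oxolane-2-carboxylic acid F7.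
   - Bu4NF (THF) removes the silyl group and the hydroxy acid lactonises to (2R,5R,8S,9R)-9-hydroxy-2,8-dimethyl-2-[(4R,8R)-4,8,12-trimethyltridecyl]-1,7-dioxaspiro[4.4]nonan-6-one F8.
   - Dess–Martin oxidation of the remaining secondary alcohol gives 10.

3. Step 7. O–H insertion of the hindered tertiary alcohol into the stabilised, cyclic acceptor/acceptor carbenoid may be sluggish, so that Wolff rearrangement or carbene dimerisation takes over.
   Fallback: it sets out from 4 and 5 and returns at 9, using a more reactive acceptor-only carbenoid and building ring T afterwards. Compound 5 is acylated with bromoacetyl bromide (pyridine, CH2Cl2, 0 °C) to ethyl (2S)-2-(2-bromoacetoxy)propanoate F9. N,N′-Ditosylhydrazine and DBU (THF, 0 °C) convert it into ethyl (2S)-2-(2-diazoacetoxy)propanoate F10. Rh2(OAc)4-catalysed O–H insertion into 4 (CH2Cl2, 20 °C) gives ethyl (2S)-2-[2-({(3R,7R,11R)-3,7,11,15-tetramethyl-1-[(4-methylbenzenesulfonyl)oxy]hexadecan-3-yl}oxy)acetoxy]propanoate F11. Dieckmann condensation (LiN(SiMe3)2, THF, −78 °C, then HCl), kept cold so that condensation outruns alkylation by the sulfonate, gives 9.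

**Further compounds**

F1 | step 9 | (2R,5R,8S,9R)-9-hydroxy-9-[(2Z)-3-iodobut-2-en-2-yl]-2,8-dimethyl-2-[(4R,8R)-4,8,12-trimethyltridecyl]-1,7-dioxaspiro[4.4]nonan-6-one | C[C@@H]1OC(=O)[C@@]2(CC[C@@](C)(CCC[C@H](C)CCC[C@H](C)CCCC(C)C)O2)[C@@]1(O)/C(C)=C(/C)I
F2 | step 8 | ethyl (5R,9R,13R)-2-(diethoxyphosphoryl)-5-hydroxy-5,9,13,17-tetramethyloctadecanoate (C2 epimers) | CCOC(=O)C(CC[C@](C)(O)CCC[C@H](C)CCC[C@H](C)CCCC(C)C)P(=O)(OCC)OCC
F3 | step 8 | ethyl (2E,4S)-4-[(tert-butyldimethylsilyl)oxy]-2-[(3R,7R,11R)-3-hydroxy-3,7,11,15-tetramethylhexadecyl]pent-2-enoate | CCOC(=O)/C(CC[C@](C)(O)CCC[C@H](C)CCC[C@H](C)CCCC(C)C)=C/[C@H](C)O[Si](C)(C)C(C)(C)C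
F4 | step 8 | (2E,4S)-4-[(tert-butyldimethylsilyl)oxy]-2-[(3R,7R,11R)-3-hydroxy-3,7,11,15-tetramethylhexadecyl]pent-2-en-1-ol | OC/C(CC[C@](C)(O)CCC[C@H](C)CCC[C@H](C)CCCC(C)C)=C/[C@H](C)O[Si](C)(C)C(C)(C)C
F5 | step 8 | {(2R,3R)-3-[(1S)-1-[(tert-butyldimethylsilyl)oxy]ethyl]-2-[(3R,7R,11R)-3-hydroxy-3,7,11,15-tetramethylhexadecyl]oxiran-2-yl}methanol | OC[C@@]1(CC[C@](C)(O)CCC[C@H](C)CCC[C@H](C)CCCC(C)C)O[C@@H]1[C@H](C)O[Si](C)(C)C(C)(C)C
F6 | step 8 | (1R,2S)-2-[(tert-butyldimethylsilyl)oxy]-1-{(2S,5R)-2-(hydroxymethyl)-5-methyl-5-[(4R,8R)-4,8,12-trimethyltridecyl]oxolan-2-yl}propan-1-ol | OC[C@@]1(CC[C@@](C)(CCC[C@H](C)CCC[C@H](C)CCCC(C)C)O1)[C@H](O)[C@H](C)O[Si](C)(C)C(C)(C)C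
F7 | step 8 | (2R,5R)-2-{(1R,2S)-2-[(tert-butyldimethylsilyl)oxy]-1-hydroxypropyl}-5-methyl-5-[(4R,8R)-4,8,12-trimethyltridecyl]oxolane-2-carboxylic acid | OC(=O)[C@@]1(CC[C@@](C)(CCC[C@H](C)CCC[C@H](C)CCCC(C)C)O1)[C@H](O)[C@H](C)O[Si](C)(C)C(C)(C)C
F8 | step 8 | (2R,5R,8S,9R)-9-hydroxy-2,8-dimethyl-2-[(4R,8R)-4,8,12-trimethyltridecyl]-1,7-dioxaspiro[4.4]nonan-6-one | C[C@@H]1OC(=O)[C@@]2(CC[C@@](C)(CCC[C@H](C)CCC[C@H](C)CCCC(C)C)O2)[C@@H]1O
F9 | step 7 | ethyl (2S)-2-(2-bromoacetoxy)propanoate | C[C@H](OC(=O)CBr)C(=O)OCC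
F10 | step 7 | ethyl (2S)-2-(2-diazoacetoxy)propanoate | C[C@H](OC(=O)C=[N+]=[N-])C(=O)OCC
F11 | step 7 | ethyl (2S)-2-[2-({(3R,7R,11R)-3,7,11,15-tetramethyl-1-[(4-methylbenzenesulfonyl)oxy]hexadecan-3-yl}oxy)acetoxy]propanoate | C[C@H](OC(=O)CO[C@@](C)(CCOS(=O)(=O)c1ccc(C)cc1)CCC[C@H](C)CCC[C@H](C)CCCC(C)C)C(=O)OCC
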